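Readings and results stem from a simulated flask with constants of no real substance; noise was put on by code.

Percent of the Sub charged was my unit, and in that unit the charge of Ptn is worth 80.0%.

all flasks: Sub 0.053 M; Ptn 0.0424 M; Ptn2 0.0556 M; Spx 1.06 mM
- dawn: Ptn3 0.089 M; temperature 20 °C; run made earlier
- midnight: Ptn3 0.14 M; temperature 53 °C; run made earlier
- Sunday's: Ptn3 0.0636 M; temperature 65 °C; time 4.0 min
- Wednesday's: Ptn3 0.0636 M; temperature 5 °C; time 4.0 min
- Saturday's: Ptn3 0.0636 M; temperature 35 °C; time 4.0 min

- dawn (time / min: Ptn3.Int / %): 10.0: 18.7; 20.0: 32.7; 30.0: 43.8; 40.0: 48.6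
- midnight (time / min: Ptn3.Int / %): 0.833: 12.9; 2.50: 34.2; 5.00: 47.8; 8.00: 51.6

(each reading ± 1 percentage point)

- the flask with the highest amount of Ptn3.Int, in percent of the Sub charged ("all alike" if they lie within 1.5 percentage points) (Sunday's / Wednesday's / Saturday's / all alike)
- final Ptn3.Int, as a percentage of the Sub charged, in Sunday's
- final Ptn3.Int, as a percentage of the Sub charged, in Wednesday's
- final Ptn3.Int, as a percentage of the Sub charged, in Saturday's

- the numbers in the tables scatter with a standard deviation of 1 percentage point

Apart from Spx, Ptn is the smallest charge, so I guessed it was the limiting reagent, with one Ptn behind each product and 80.0% as the roof. But the last readings stood lower, at 48.6% at dawn and 51.6% at midnight. So I supposed that a side path competes with Ptn3 for what Ptn turns over.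

From the midnight run I got 0.688 for the capture odds per equivalent, meaning the product divided by the rest of the Ptn allowance, per charge of Ptn3 as a fraction of the Sub charge. The dawn run gave 0.922. Both runs were still rising over their last intervals, though, dawn by 4.8 points and midnight by 3.8 points, so I took both figures as somewhat low. Midnight's lower value suggested that heat favours the side path.

A further objection was that the two last readings lie only 3 points apart although Ptn3 differed, which could mean a hard stop independent of Ptn3. The two runs changed temperature and Ptn3 together and do not exclude that, so I kept the odds as a bet. In the three new flasks Ptn3 is 1.20 of the Sub charge, so midnight's odds gave me an estimate of 36.2% for where Sunday's stops. Could Sunday's get there in 4.0 min? The midnight run held 92.6% of its last reading at 5.00 min, and Sunday's is hotter but has less Ptn3, so I expected it near that estimate, with some doubt.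

The forecast gave 40% for Sunday's, within 30% to 53%, then 2.3% for Wednesday's and 12.5% for Saturday's, on the ground that “the hottest flask leads unless side reactions intervene”. Its Sunday's figure stands above my estimate.

The flasks gave 30.4% in Sunday's, 0.211% in Wednesday's and 16.7% in Saturday's.

    Ptn3 + Int → Ptn3.Int (k = 0.270 M⁻¹ s⁻¹, Ea = 49.0 kJ mol⁻¹)
    Int → Ofp (k = 0.00640 s⁻¹, Ea = 82.0 kJ mol⁻¹)
    Sub + Int → Sub.Int (k = 0.110 M⁻¹ s⁻¹, Ea = 39.0 kJ mol⁻¹)
    Sub + Ptn → Sub.Ptn (k = 0.230 M⁻¹ s⁻¹, Ea = 47.0 kJ mol⁻¹)
    Int + Spx → Int.Spx (k = 0.0570 M⁻¹ s⁻¹, Ea = 72.0 kJ mol⁻¹)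
    Ptn2 + Sub.Ptn → Int (k = 0.0950 M⁻¹ s⁻¹, Ea = 58.0 kJ mol⁻¹)
    (constants at 35 °C)

At 35 °C, in Saturday's with Ptn3 at its charge, Ptn3 takes Int at 2.68 times the rate of Int going to Ofp. The Ofp step's activation energy is higher by 33.0 kJ mol⁻¹, and in Sunday's at 4.00 min Ofp stands at 40.9% against 30.4% of Ptn3.Int, with 1.43% of its Ptn left. Sunday's held 32.4% at 40.0 min, which is capture odds per equivalent of 0.567. Dawn's odds put Saturday's at 42.0%, and at 40.0 min Saturday's held 48.5%.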